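The vessel is what differs here: violet is a stirred flow tank (CSTR) at steady state with mean residence time τ, grey a flask dosed at a steady rate and then left, and blue a closed flask charged at once, with the same amounts in each.

| flask | starting material | catalyst | remark | time |
|---|---|---|---|---|
| Tuesday's | 0.059 M | 6.8 mol% | run made earlier |  |
| Sunday's | 0.083 M | 6.8 mol% | run made earlier |  |
| Saturday's | 0.13 M | 6.8 mol% | run made earlier |  |
| violet | 0.059 M | 6.8 mol% | one stirred flow tank at steady state, fed with the mixture as stated, mean residence time 30 min |  |
| grey | 0.059 M (fed, over 15.0 min) | 6.8 mol% | a stirred flask in which starting material is dosed at a steady rate over 15.0 min without added volume, worked up at 30 min | 30 min |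
| blue | 0.059 M | 6.8 mol% | a closed flask charged with all of it at once and left for 30 min | 30 min |

| run | time / min | target / % | starting material / % |
|---|---|---|---|
| Tuesday's | 2.50 | 0 | 79 |
| Tuesday's | 6.00 | 6 | 60 |
| Tuesday's | 12.0 | 13 | 36 |
| Tuesday's | 30.0 | 30 | 8 |
| Sunday's | 8.00 | 8 | 50 |
| Sunday's | 15.0 | 19 | 25 |
| Sunday's | 25.0 | 32 | 12 |
| Sunday's | 30.0 | 35 | 8 |
| Saturday's | 2.50 | 2 | 80 |
| Saturday's | 6.00 | 8 | 58 |
| Saturday's | 12.0 | 16 | 33 |
| Saturday's | 30.0 | 35 | 9 |

(standard deviation of a reading: 1.5 percentage points)

1. order of the set-ups by the amount of target at the outlet or at the end, in percent of the starting material put in, highest first (violet / grey / blue)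
2. amount of target at the outlet or at the end, in percent of the starting material put in, violet
3. amount of target at the outlet or at the end, in percent of the starting material put in, grey
4. amount of target at the outlet or at the end, in percent of the starting material put in, blue

- the stated concentrations are those of everything mixed, before any reaction; amounts are the same in each set-up
- what was read earlier has a scatter of 1.5 percentage points, one standard deviation
- the feed brings no volume worth counting
- the earlier runs were made in a closed, stirred flask
- a reading or a percentage of target counts all its forms, free or not
- a reading of starting material is of its free form alone

Two views of these runs dispute the tank. Both treat the loss of starting material as first-order. From Tuesday's last reading I take the rate constant k = 0.0842 min⁻¹. The fraction A of free starting material left is then 1/(1 + kτ) = 28.4% in violet and, by integrating the dose, 16.1% in grey.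

The forecast counts minutes: target rises at about 1.1 %/min, and in violet “the tank leaves 28% starting material and the intermediate stays high”. It gives 32% for violet, 28% for grey and 31% for blue, in the order violet > blue > grey.

I divide the target found by the free starting material lost at the same reading, and this ratio still depends on when it is read. Tuesday's last reading gives 0.326; I call this S, the integral selectivity, the target found per free starting material gone. Holding S at that value, I estimate the yield as S(1 − A), which is 23.4% for violet and 27.4% for grey, while blue repeats Tuesday's 30%. So I rank blue above grey and grey above violet, because the tank leaves more starting material unused than the dosed flask. My figures for violet and grey lean high: S read at 12.0 min is 0.203, lower than at 30.0 min, and part of the material in those vessels is younger than τ.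

The flasks give 21.4% for violet, 23.9% for grey and 30.5% for blue, in the order blue > grey > violet.

    starting material → intermediate (k = 5.86 × 10⁻⁴ s⁻¹)
    catalyst + intermediate → catalyst + target (k = 0.390 M⁻¹ s⁻¹)
    starting material → uncatalysed product (k = 8.33 × 10⁻⁴ s⁻¹)
    starting material + target ⇌ idle adduct, settled at all times (K = 7.53 M⁻¹)

The order is the one S gave, and violet lies 11 percentage points below the forecast. The clock view keeps the closed flask charged at once: blue gives 30.5% against its 31%. In grey, 16% free starting material is left, so S there is 0.285, lower than Tuesday's. The same reckoning on blue read at 8.0 min takes Tuesday's S from its nearest reading, at 6.00 min, which is 0.150, and with the loss from k it gives 7.35% target. That flask holds 50% free starting material and 6.63% target.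

The earlier runs and the new flask are calculated with made-up constants, noise included.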